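Assumption: the target is read from the SMILES as the (2R,3R,4aS,5S,8aR,5′R) isomer; ring atoms of all intermediates are labelled with the decahydroquinoline numbering of the target (C2–C8a) and the side chain C1′–C8′.

**Retrosynthetic overview**
- Last step: the piperidine ring, its N1–C2 bond, the C3–O ester bond and the C2/C3 stereocentres are made together from an all-cis 2-[(Z)-but-2-enyl]cyclohexylamine and (E)-oct-2-enoic acid by an iodine-mediated amino-acyloxylation (aziridinium ring expansion).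
- The (Z)-butenyl arm comes from an ester arm (half-reduction, Wittig); the all-cis C4a/C5/C8a triad comes from face-selective hydrogenation of a tetrasubstituted enecarbamate.
- The enecarbamate (C8a–N bond) comes from Pd-catalysed coupling of an enol triflate with tert-butyl carbamate; the triflate comes from asymmetric conjugate addition of the side-chain zinc reagent to methyl (6-oxocyclohexenyl)acetate (sets C5) with enolate triflation.
- The side chain comes from (R)-2-propyloxirane and allylMgBr (C5′); the enone comes from cyclohex-2-enone (α-iodination, Negishi coupling).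
- Ring order: the carbocycle is bought as cyclohexenone; the piperidine ring is closed last.

**Route**

Step 1
Reactants: 1 (R)-2-propyloxirane; 2 allylmagnesium bromide
Product: 3 (4R)-oct-7-en-4-ol
Conditions: allylMgBr (1.3 equiv), CuI (10 mol %), THF, −30 → 0 °C; aq NH4Cl
Reagents that add atoms: none
Why: Copper-catalysed SN2 opening of the terminal epoxide at its unsubstituted carbon by the allyl Grignard reagent leaves the (R) carbinol centre (later C5′) untouched.

Step 2
Reactants: 3 (4R)-oct-7-en-4-ol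
Product: 4 tert-butyl(dimethyl){[(4R)-oct-7-en-4-yl]oxy}silane
Conditions: TBSCl, imidazole, DMF, rt
Reagents that add atoms: tert-butyldimethylsilyl chloride, CC(C)(C)[Si](C)(C)Cl
Why: Standard silyl ether formation masks the carbinol through the organozinc, triflation and hydride steps and is removed later by acid.

Step 3
Reactants: 5 cyclohex-2-en-1-one
Product: 6 2-iodocyclohex-2-en-1-one
Conditions: I2 (1.5 equiv), pyridine/CH2Cl2 (1:1), 0 °C → rt
Reagents that add atoms: iodine, II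
Why: Amine-mediated α-iodination of the enone (conjugate addition of pyridine, iodination of the enolate, elimination) gives the α-iodoenone as a cross-coupling handle.

Step 4
Reactants: 6 2-iodocyclohex-2-en-1-one
Product: 7 methyl 2-(6-oxocyclohex-1-en-1-yl)acetate
Conditions: BrZnCH2CO2Me (1.5 equiv, from methyl bromoacetate and Zn dust, THF), Pd(PPh3)4 (5 mol %), THF, 45 °C
Reagents that add atoms: methyl bromoacetate, COC(=O)CBr
Why: Negishi coupling of the Reformatsky zinc reagent with the α-iodoenone under zerovalent palladium installs the two-carbon ester arm (later C4 and C3) faster than the reagent adds to the ketone.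

Step 5
Reactants: 4 tert-butyl(dimethyl){[(4R)-oct-7-en-4-yl]oxy}silane; 7 methyl 2-(6-oxocyclohex-1-en-1-yl)acetate
Product: 11 methyl 2-[(6S)-6-[(5R)-5-[(tert-butyldimethylsilyl)oxy]octyl]-2-[(trifluoromethanesulfonyl)oxy]cyclohex-1-en-1-yl]acetate, via alkyl(diethyl)borane 8 (not isolated), via dialkylzinc 9 (not isolated), via zinc enolate 10 (not isolated)
Conditions: 4 (2.4 equiv), Et2BH, 0 °C → rt; Et2Zn, 0 °C, then volatiles removed in vacuo; 7 (1.0 equiv), Cu(OTf)2 (2 mol %), (S,R,R)-BINOL bis(1-phenylethyl)amine phosphoramidite (4 mol %), toluene, −30 °C; Tf2O (1.5 equiv), −30 → 0 °C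
Reagents that add atoms: trifluoromethanesulfonic anhydride, O=S(=O)(OS(=O)(=O)C(F)(F)F)C(F)(F)F
Why: Hydroboration and boron-to-zinc exchange turn the alkene into a dialkylzinc, whose copper-phosphoramidite-catalysed asymmetric conjugate addition to the α-substituted enone sets C5 (S) by ligand control, and O-triflation of the regiodefined zinc enolate fixes the tetrasubstituted C4a=C8a double bond.

Step 6
Reactants: 11 methyl 2-[(6S)-6-[(5R)-5-[(tert-butyldimethylsilyl)oxy]octyl]-2-[(trifluoromethanesulfonyl)oxy]cyclohex-1-en-1-yl]acetate; 12 tert-butyl carbamate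
Product: 13 methyl 2-[(6S)-2-[(tert-butoxycarbonyl)amino]-6-[(5R)-5-[(tert-butyldimethylsilyl)oxy]octyl]cyclohex-1-en-1-yl]acetate
Conditions: Pd2(dba)3 (2.5 mol %), Xantphos (7.5 mol %), Cs2CO3 (1.5 equiv), 1,4-dioxane, 80 °C
Reagents that add atoms: none
Why: Palladium-catalysed C–N cross-coupling (Buchwald–Hartwig-type amidation of an enol triflate) forms the C8a–N bond and gives an enecarbamate that is stable as the enamide tautomer, so the double-bond position is kept.

Step 7
Reactants: 13 methyl 2-[(6S)-2-[(tert-butoxycarbonyl)amino]-6-[(5R)-5-[(tert-butyldimethylsilyl)oxy]octyl]cyclohex-1-en-1-yl]acetate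
Product: 14 methyl 2-[(1S,2R,6S)-2-[(tert-butoxycarbonyl)amino]-6-[(5R)-5-[(tert-butyldimethylsilyl)oxy]octyl]cyclohexyl]acetate
Conditions: H2 (50 bar), 5% Rh/Al2O3, EtOAc, rt
Reagents that add atoms: none
Why: Heterogeneous syn-hydrogenation of the tetrasubstituted enecarbamate from the face opposite the C5 chain (held pseudoaxial by allylic 1,2-strain with the ester arm) sets C4a (S) and C8a (R) and gives the all-cis triad.

Step 8
Reactants: 14 methyl 2-[(1S,2R,6S)-2-[(tert-butoxycarbonyl)amino]-6-[(5R)-5-[(tert-butyldimethylsilyl)oxy]octyl]cyclohexyl]acetate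
Product: 16 tert-butyl N-[(1R,2S,3S)-2-[(2Z)-but-2-en-1-yl]-3-[(5R)-5-[(tert-butyldimethylsilyl)oxy]octyl]cyclohexyl]carbamate, via aldehyde 15 (not isolated)
Conditions: i-Bu2AlH (2.2 equiv), toluene, −78 °C; then Ph3P=CHCH3 (from EtPPh3Br and KN(SiMe3)2, THF), −78 °C → rt
Reagents that add atoms: ethyltriphenylphosphonium bromide, CC[P+](c1ccccc1)(c1ccccc1)c1ccccc1.[Br-]
Why: Half-reduction of the methyl ester to the aldehyde and in-situ Wittig olefination with the unstabilised ylide under salt-free conditions gives the (Z)-alkene through the kinetically favoured cis-oxaphosphetane.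

Step 9
Reactants: 16 tert-butyl N-[(1R,2S,3S)-2-[(2Z)-but-2-en-1-yl]-3-[(5R)-5-[(tert-butyldimethylsilyl)oxy]octyl]cyclohexyl]carbamate
Product: 17 (4R)-8-[(1S,2S,3R)-3-amino-2-[(2Z)-but-2-en-1-yl]cyclohexyl]octan-4-ol
Conditions: HCl (3 M in MeOH), 0 °C → rt; aq K2CO3 work-up
Reagents that add atoms: none
Why: Acidolysis of the Boc carbamate and acid-catalysed methanolysis of the silyl ether in one operation give the free amino alcohol without touching the (Z)-alkene or any stereocentre.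

Step 10
Reactants: 17 (4R)-8-[(1S,2S,3R)-3-amino-2-[(2Z)-but-2-en-1-yl]cyclohexyl]octan-4-ol; 18 (2E)-oct-2-enoic acid
Product: 21 (2R,3R,4aS,5S,8aR)-5-[(5R)-5-hydroxyoctyl]-2-methyldecahydroquinolin-3-yl (2E)-oct-2-enoate, via iodoethylpyrrolidine 19 (not isolated), via aziridinium ion 20 (not isolated)
Conditions: 18 (3 equiv), Ag2O (1.1 equiv), MeCN, 4 Å MS, rt, dark; then 17, I2 (1.05 equiv), −20 °C → rt, then 40 °C; filter, aq Na2S2O3/NaHCO3
Reagents that add atoms: none
Why: Proposed new method: an aza-Prévost amino-acyloxylation, in which the acyl hypoiodite formed from the silver carboxylate and I2 iodinates the (Z)-alkene, the free primary amine closes 5-exo anti to iodine with the iodoethyl arm on the convex face of the cis-fused bicycle (19), the resulting secondary amine displaces iodide with silver assistance to give the cis-aziridinium ion 20, and a second carboxylate opens it at the ring-fusion carbon C3 with inversion to the ring-expanded piperidine, so that two inversions on the (Z)-alkene give the cis 2-methyl/3-acyloxy pair (C2 R, C3 R) on the face of H-4a and H-8a while the electron-poor enoate and the remote hydroxyl stay inert; the closest known reaction types are the Prévost iodo-acyloxylation of alkenes, ring-closing iodoamination, and the aziridinium ring expansion of 2-(1-haloalkyl)pyrrolidines to 3-oxygenated piperidines.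

**Compound list**

1 | (R)-2-propyloxirane | CCC[C@@H]1CO1 | starting material
2 | allylmagnesium bromide | C=CC[Mg]Br | starting material
3 | (4R)-oct-7-en-4-ol | CCC[C@@H](O)CCC=C | intermediate
4 | tert-butyl(dimethyl){[(4R)-oct-7-en-4-yl]oxy}silane | CCC[C@@H](O[Si](C)(C)C(C)(C)C)CCC=C | intermediate
5 | cyclohex-2-en-1-one | O=C1C=CCCC1 | starting material
6 | 2-iodocyclohex-2-en-1-one | O=C1CCCC=C1I | intermediate
7 | methyl 2-(6-oxocyclohex-1-en-1-yl)acetate | COC(=O)CC1=CCCCC1=O | intermediate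
8 | {(5R)-5-[(tert-butyldimethylsilyl)oxy]octyl}(diethyl)borane | CCB(CC)CCCC[C@H](O[Si](C)(C)C(C)(C)C)CCC | intermediate (not isolated)
9 | bis{(5R)-5-[(tert-butyldimethylsilyl)oxy]octyl}zinc | CCC[C@@H](O[Si](C)(C)C(C)(C)C)CCCC[Zn]CCCC[C@H](O[Si](C)(C)C(C)(C)C)CCC | intermediate (not isolated)
10 | alkylzinc enolate, methyl 2-[(6S)-6-R-2-(R-zinciooxy)cyclohex-1-en-1-yl]acetate with R = (5R)-5-[(tert-butyldimethylsilyl)oxy]octyl | COC(=O)CC1=C(O[Zn]CCCC[C@H](O[Si](C)(C)C(C)(C)C)CCC)CCC[C@@H]1CCCC[C@H](O[Si](C)(C)C(C)(C)C)CCC | intermediate (not isolated)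
11 | methyl 2-[(6S)-6-[(5R)-5-[(tert-butyldimethylsilyl)oxy]octyl]-2-[(trifluoromethanesulfonyl)oxy]cyclohex-1-en-1-yl]acetate | COC(=O)CC1=C(OS(=O)(=O)C(F)(F)F)CCC[C@@H]1CCCC[C@H](O[Si](C)(C)C(C)(C)C)CCC | intermediate
12 | tert-butyl carbamate | CC(C)(C)OC(N)=O | starting material
13 | methyl 2-[(6S)-2-[(tert-butoxycarbonyl)amino]-6-[(5R)-5-[(tert-butyldimethylsilyl)oxy]octyl]cyclohex-1-en-1-yl]acetate | COC(=O)CC1=C(NC(=O)OC(C)(C)C)CCC[C@@H]1CCCC[C@H](O[Si](C)(C)C(C)(C)C)CCC | intermediate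
14 | methyl 2-[(1S,2R,6S)-2-[(tert-butoxycarbonyl)amino]-6-[(5R)-5-[(tert-butyldimethylsilyl)oxy]octyl]cyclohexyl]acetate (all-cis) | COC(=O)C[C@H]1[C@@H](CCCC[C@H](O[Si](C)(C)C(C)(C)C)CCC)CCC[C@H]1NC(=O)OC(C)(C)C | intermediate
15 | tert-butyl N-[(1R,2S,3S)-3-[(5R)-5-[(tert-butyldimethylsilyl)oxy]octyl]-2-(2-oxoethyl)cyclohexyl]carbamate | O=CC[C@H]1[C@@H](CCCC[C@H](O[Si](C)(C)C(C)(C)C)CCC)CCC[C@H]1NC(=O)OC(C)(C)C | intermediate (not isolated)
16 | tert-butyl N-[(1R,2S,3S)-2-[(2Z)-but-2-en-1-yl]-3-[(5R)-5-[(tert-butyldimethylsilyl)oxy]octyl]cyclohexyl]carbamate | C/C=C\C[C@H]1[C@@H](CCCC[C@H](O[Si](C)(C)C(C)(C)C)CCC)CCC[C@H]1NC(=O)OC(C)(C)C | intermediate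
17 | (4R)-8-[(1S,2S,3R)-3-amino-2-[(2Z)-but-2-en-1-yl]cyclohexyl]octan-4-ol | C/C=C\C[C@H]1[C@@H](CCCC[C@H](O)CCC)CCC[C@H]1N | intermediate
18 | (2E)-oct-2-enoic acid | CCCCC/C=C/C(=O)O | starting material
19 | (4R)-8-[(2S,3aS,4S,7aR)-2-[(1S)-1-iodoethyl]octahydro-1H-indol-4-yl]octan-4-ol | C[C@H](I)[C@@H]1C[C@H]2[C@@H](CCCC[C@H](O)CCC)CCC[C@H]2N1 | intermediate (not isolated)
20 | cis-aziridinium ion from 19 (N-protonated; N bonded to C8a, C3 and C2; C2 R, C3 S, 4aS, 5S, 8aR, 5′R) | C[C@@H]1[C@@H]2C[C@H]3[C@@H](CCCC[C@H](O)CCC)CCC[C@H]3[NH+]12 | intermediate (not isolated)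
21 | (2R,3R,4aS,5S,8aR)-5-[(5R)-5-hydroxyoctyl]-2-methyldecahydroquinolin-3-yl (2E)-oct-2-enoate | CCCCC/C=C/C(=O)O[C@@H]1C[C@H]2[C@@H](CCCC[C@H](O)CCC)CCC[C@H]2N[C@@H]1C | target

**Step count and risks**

Total step count: 10. Longest linear sequence: 8 steps (steps 3–10 from cyclohex-2-en-1-one, or steps 1, 2 and 5–10 from the epoxide).

The three steps most likely to fail are step 10, step 5 and step 7.

Step 10 is the proposed new amino-acyloxylation. It can fail through poor facial selectivity in the iodoamination, opening of the aziridinium ion at C2 instead of C3, or oxidation of the free amine. The fallback uses known chemistry, sets out from 16 and comes back at 21.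
- 16 is N-deprotected selectively (TMSOTf, 2,6-lutidine; then MeOH) to (1R,2S,3S)-2-[(2Z)-but-2-en-1-yl]-3-[(5R)-5-[(tert-butyldimethylsilyl)oxy]octyl]cyclohexan-1-amine F1.
- 2-Nitrobenzenesulfonyl chloride and Et3N convert it into the N-nosyl sulfonamide F2.
- The established metal-free aminotrifluoroacetoxylation with the trivalent iodine reagent PhI(OCOCF3)2 in CH2Cl2 closes the ring by the same anti 5-exo, aziridinium, ring-expansion course to the N-nosyl decahydroquinolin-3-yl trifluoroacetate F3.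
- K2CO3 in MeOH cleaves this to the N-nosyl decahydroquinolin-3-ol F4.
- Fukuyama removal of the nosyl group (PhSH, K2CO3, MeCN), done before any enoate is present, gives the silyl-protected amino alcohol F5.
- Boc2O gives the N-Boc alcohol F6.
- Yamaguchi esterification with 18 (2,4,6-trichlorobenzoyl chloride, Et3N, DMAP) gives the N-Boc ester F7.
- Aqueous CF3CO2H removes Boc and the silyl ether and returns to 21.

Step 5 can fail because the α-substituted enone is a sluggish acceptor for the functionalised dialkylzinc (low conversion or low ee) or because the zinc enolate is triflated incompletely. The fallback sets out from 4 and comes back at 11.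
- Commercial cyclohexane-1,3-dione is C-alkylated with methyl bromoacetate (KOH, H2O) to methyl 2-(2,6-dioxocyclohexyl)acetate F8.
- Tf2O and pyridine convert it into the vinylogous triflate methyl 2-[6-oxo-2-[(trifluoromethanesulfonyl)oxy]cyclohex-1-en-1-yl]acetate F9.
- 4 is hydroborated with 9-BBN to 9-[(5R)-5-[(tert-butyldimethylsilyl)oxy]octyl]-9-borabicyclo[3.3.1]nonane F10.
- Suzuki–Miyaura coupling of F9 and F10 (Pd(dppf)Cl2, K3PO4, THF/H2O) gives the tetrasubstituted enone methyl 2-[2-[(5R)-5-[(tert-butyldimethylsilyl)oxy]octyl]-6-oxocyclohex-1-en-1-yl]acetate F11.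
- Copper hydride asymmetric conjugate reduction (Cu(OAc)2, DTBM-SEGPHOS in the antipode that gives 6S, PhMe2SiH) then sets C5 by hydride delivery and gives the (6S)-configured dimethylphenylsilyl enol ether F12.
- CsF and PhN(SO2CF3)2 convert F12 into 11.

Step 7 can fail because the tetrasubstituted, Boc-shielded enecarbamate hydrogenates slowly or with double-bond migration that erodes the cis C4a/C8a relationship. The fallback sets out from 13 and comes back at 16.
- 13 is freed of Boc (TMSOTf, 2,6-lutidine; then MeOH) and warmed in toluene, so that the enamine closes onto the ester and gives the flat bicyclic ene-lactam (4S)-4-[(5R)-5-[(tert-butyldimethylsilyl)oxy]octyl]-1,3,4,5,6,7-hexahydro-2H-indol-2-one F13.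
- Hydrogenation of this unhindered enamide (Pd/C, H2, AcOH) from the face away from the C4 chain gives the all-cis, cis-fused lactam (3aS,4S,7aR)-4-[(5R)-5-[(tert-butyldimethylsilyl)oxy]octyl]octahydro-2H-indol-2-one F14.
- Boc2O and DMAP give the N-Boc lactam F15.
- i-Bu2AlH at −78 °C gives the N-Boc hemiaminal F16, the ring form of 15.
- The Wittig reaction of step 8 opens F16 to 16.

Further compounds
F1 | step 10 | (1R,2S,3S)-2-[(2Z)-but-2-en-1-yl]-3-[(5R)-5-[(tert-butyldimethylsilyl)oxy]octyl]cyclohexan-1-amine | C/C=C\C[C@H]1[C@@H](CCCC[C@H](O[Si](C)(C)C(C)(C)C)CCC)CCC[C@H]1N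
F2 | step 10 | N-[(1R,2S,3S)-2-[(2Z)-but-2-en-1-yl]-3-[(5R)-5-[(tert-butyldimethylsilyl)oxy]octyl]cyclohexyl]-2-nitrobenzenesulfonamide | C/C=C\C[C@H]1[C@@H](CCCC[C@H](O[Si](C)(C)C(C)(C)C)CCC)CCC[C@H]1NS(=O)(=O)c2ccccc2[N+](=O)[O-]
F3 | step 10 | (2R,3R,4aS,5S,8aR)-5-[(5R)-5-[(tert-butyldimethylsilyl)oxy]octyl]-2-methyl-1-(2-nitrobenzenesulfonyl)decahydroquinolin-3-yl trifluoroacetate | FC(F)(F)C(=O)O[C@@H]1C[C@H]2[C@@H](CCCC[C@H](O[Si](C)(C)C(C)(C)C)CCC)CCC[C@H]2N(S(=O)(=O)c3ccccc3[N+](=O)[O-])[C@@H]1C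
F4 | step 10 | (2R,3R,4aS,5S,8aR)-5-[(5R)-5-[(tert-butyldimethylsilyl)oxy]octyl]-2-methyl-1-(2-nitrobenzenesulfonyl)decahydroquinolin-3-ol | O[C@@H]1C[C@H]2[C@@H](CCCC[C@H](O[Si](C)(C)C(C)(C)C)CCC)CCC[C@H]2N(S(=O)(=O)c3ccccc3[N+](=O)[O-])[C@@H]1C
F5 | step 10 | (2R,3R,4aS,5S,8aR)-5-[(5R)-5-[(tert-butyldimethylsilyl)oxy]octyl]-2-methyldecahydroquinolin-3-ol | O[C@@H]1C[C@H]2[C@@H](CCCC[C@H](O[Si](C)(C)C(C)(C)C)CCC)CCC[C@H]2N[C@@H]1C
F6 | step 10 | tert-butyl (2R,3R,4aS,5S,8aR)-5-[(5R)-5-[(tert-butyldimethylsilyl)oxy]octyl]-3-hydroxy-2-methyloctahydroquinoline-1(2H)-carboxylate | O[C@@H]1C[C@H]2[C@@H](CCCC[C@H](O[Si](C)(C)C(C)(C)C)CCC)CCC[C@H]2N(C(=O)OC(C)(C)C)[C@@H]1C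
F7 | step 10 | tert-butyl (2R,3R,4aS,5S,8aR)-5-[(5R)-5-[(tert-butyldimethylsilyl)oxy]octyl]-2-methyl-3-{[(2E)-oct-2-enoyl]oxy}octahydroquinoline-1(2H)-carboxylate | CCCCC/C=C/C(=O)O[C@@H]1C[C@H]2[C@@H](CCCC[C@H](O[Si](C)(C)C(C)(C)C)CCC)CCC[C@H]2N(C(=O)OC(C)(C)C)[C@@H]1C
F8 | step 5 | methyl 2-(2,6-dioxocyclohexyl)acetate | COC(=O)CC1C(=O)CCCC1=O
F9 | step 5 | methyl 2-[6-oxo-2-[(trifluoromethanesulfonyl)oxy]cyclohex-1-en-1-yl]acetate | COC(=O)CC1=C(OS(=O)(=O)C(F)(F)F)CCCC1=O
F10 | step 5 | 9-[(5R)-5-[(tert-butyldimethylsilyl)oxy]octyl]-9-borabicyclo[3.3.1]nonane | CCC[C@@H](O[Si](C)(C)C(C)(C)C)CCCCB1C2CCCC1CCC2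
F11 | step 5 | methyl 2-[2-[(5R)-5-[(tert-butyldimethylsilyl)oxy]octyl]-6-oxocyclohex-1-en-1-yl]acetate | COC(=O)CC1=C(CCCC[C@H](O[Si](C)(C)C(C)(C)C)CCC)CCCC1=O
F12 | step 5 | methyl 2-[(6S)-6-[(5R)-5-[(tert-butyldimethylsilyl)oxy]octyl]-2-[(dimethylphenylsilyl)oxy]cyclohex-1-en-1-yl]acetate | COC(=O)CC1=C(O[Si](C)(C)c2ccccc2)CCC[C@@H]1CCCC[C@H](O[Si](C)(C)C(C)(C)C)CCC
F13 | step 7 | (4S)-4-[(5R)-5-[(tert-butyldimethylsilyl)oxy]octyl]-1,3,4,5,6,7-hexahydro-2H-indol-2-one | O=C1CC2=C(N1)CCC[C@@H]2CCCC[C@H](O[Si](C)(C)C(C)(C)C)CCC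
F14 | step 7 | (3aS,4S,7aR)-4-[(5R)-5-[(tert-butyldimethylsilyl)oxy]octyl]octahydro-2H-indol-2-one | O=C1C[C@H]2[C@@H](CCCC[C@H](O[Si](C)(C)C(C)(C)C)CCC)CCC[C@H]2N1
F15 | step 7 | tert-butyl (3aS,4S,7aR)-4-[(5R)-5-[(tert-butyldimethylsilyl)oxy]octyl]-2-oxooctahydro-1H-indole-1-carboxylate | O=C1C[C@H]2[C@@H](CCCC[C@H](O[Si](C)(C)C(C)(C)C)CCC)CCC[C@H]2N1C(=O)OC(C)(C)C
F16 | step 7 | tert-butyl (3aS,4S,7aR)-4-[(5R)-5-[(tert-butyldimethylsilyl)oxy]octyl]-2-hydroxyoctahydro-1H-indole-1-carboxylate (both C2 epimers) | OC1C[C@H]2[C@@H](CCCC[C@H](O[Si](C)(C)C(C)(C)C)CCC)CCC[C@H]2N1C(=O)OC(C)(C)C
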